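The numbers were chosen freely; the result is computed.

**Two roads.** Each D that leaves the flask leaves by one of two steps: G turns it into J, or Q turns it into Lx. The fractions of the charge found as Lx, as D left, and as material that has passed through J therefore add up to one. Qo comes from J, which E carries through Ky with the help of Q, and G can slip away into Z.

    D + G → G + J (k1 = 320 M⁻¹ h⁻¹)
    E + J ⇌ Ky (K2 = 3.1 M⁻¹, k2 = 16000 M⁻¹ h⁻¹)
    Q + Ky → E + Qo (k3 = 340 M⁻¹ h⁻¹)
    G ⇌ Z (K4 = 0.65, k4 = 0.083 h⁻¹)
    2 E ⇌ X, settled at all times (K5 = 16000 M⁻¹)
    D + Q → Lx (k6 = 0.38 M⁻¹ h⁻¹)

| setting | Thursday's | Friday's | Monday's | Wednesday's | Sunday's |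
|---|---|---|---|---|---|
| D | 0.30 M | 0.30 M | 0.30 M | 0.30 M | 0.30 M |
| Q | 0.500 equiv | 1.00 equiv | 2.00 equiv | 4.00 equiv | 8.00 equiv |
| G | 0.1 mol% | 0.1 mol% | 0.1 mol% | 0.1 mol% | 0.1 mol% |
| E | 0.1 mol% | 0.1 mol% | 0.1 mol% | 0.1 mol% | 0.1 mol% |
| time | 2.5 d | 2.5 d | 2.5 d | 2.5 d | 2.5 d |

- amount of Qo at the end, in percent of the D charged for Thursday's, Friday's, Monday's, Wednesday's, Sunday's, in this order
- the course of these numbers from the first flask to the last (falls, then rises / hardly changes / falls all the way / rises all the way / rises, then falls)

- two of one species on the left: rate k times its square, two consumed each time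
- "hardly changes" means that all values lie within two and a half points (for a concentration: within two and a half percent of the largest)
- run time (Thursday's): 2.5 d

**The split.** Both steps carry D as a factor, so D drops out of their ratio, and the contest is G against Q. The equivalents of Q at which the two steps take D equally, the selectivity factor here, are the rate constant of the step through G times G's loading, over the rate constant of the step to Lx. That gives 0.842; call it the split. With G and Q held as charged, the share of D that passes through J is then the split over the split plus the equivalents of Q.

**Turned round.** A row that keeps rising asks for a good share through J even in Sunday's flask, the richest in Q, and the two steps take D equally there, Q as charged, at a split of 8.00. The split of this flask stands ten times lower. G may be taken as charged in Sunday's flask because D's half-life by the step to Lx, Q as charged, is 0.760 h, shorter than the 3.29 h in which G and Z relax, a half-life told for Thursday's. The reckoning made here gives Sunday's flask 9.52% through J. It stops there: it gives a share, not the pace at which J becomes Qo, so the flasks poor in Q stay open.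

**The forecast.** The forecast gives 10%, 19%, 24%, 17% and 10%, a course that rises, then falls. For Sunday's flask its 10% stands beside the 9.52% reckoned here. At high Q, it holds, “the side reaction outruns G”.

**The flask.** The row reads 10.6%, 19.5%, 24.1%, 17.0% and 9.39%, a course that rises, then falls, with the turn read near 1.8 equiv. J left at the end stands at 57.2% in Thursday's flask, 29.0% in Friday's and 5.90% in Monday's. With G and Q held as charged, the split gives Monday's flask 29.6% through J, and there Qo and J together end at 30.0%, of which J is 5.90%.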